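**Assumption:** The target (C26H30O5) has no stereocentre and no stereogenic double bond. It is achiral, so "single enantiomer" needs no action. It is drawn as the diketo tautomer, which equilibrates with its enol.

## Retrosynthetic overview
1. Target 13 comes from bis-MOM diketone 12 by global MOM removal.
2. 12 is cut at the central C(O)–CH2 bond: a new oxidative NHC/Mg(II) cross-dehydrogenative C-acylation joins methyl ketone 5 (ring A) and aldehyde 8 (ring B).
3. 5 comes from hindered iodide 4 by Stille prenylation; 4 comes from 2,4-dihydroxyacetophenone 1 by C3-iodination, 4-O-MOM protection and 2-O-methylation.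
4. 8 comes from iodide 7 by Stille prenylation; 7 comes from 4-hydroxy-3-iodobenzaldehyde 6 by MOM protection.
5. No ring is formed. Both benzene rings are bought, and there is no stereocentre to set.

## Route

Step 1
Reactants: 1 1-(2,4-dihydroxyphenyl)ethanone
Product: 2 1-(2,4-dihydroxy-3-iodophenyl)ethanone
Conditions: I2 (0.4 equiv), HIO3 (0.2 equiv), EtOH/H2O, 35 °C
Reagents that add atoms: iodine, II; iodic acid, OI(=O)=O
Why: Electrophilic aromatic iodination goes to C3, the carbon ortho to both hydroxyls, and the oxidant recycles iodide so that water is the only by-product.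

Step 2
Reactants: 2 1-(2,4-dihydroxy-3-iodophenyl)ethanone
Product: 3 1-[2-hydroxy-3-iodo-4-(methoxymethoxy)phenyl]ethanone
Conditions: MOMCl (1.1 equiv), K2CO3 (1.5 equiv), acetone, 0 °C to rt
Reagents that add atoms: chloromethyl methyl ether, COCCl
Why: Williamson-type O-alkylation takes only the free, more acidic 4-OH, because the 2-OH is locked in a hydrogen bond to the acetyl carbonyl.

Step 3
Reactants: 3 1-[2-hydroxy-3-iodo-4-(methoxymethoxy)phenyl]ethanone
Product: 4 1-[3-iodo-2-methoxy-4-(methoxymethoxy)phenyl]ethanone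
Conditions: MeI (2 equiv), K2CO3 (2 equiv), DMF, 50 °C
Reagents that add atoms: iodomethane, CI
Why: Williamson O-methylation of the chelated phenol proceeds in warm polar aprotic medium, and the MOM ether, aryl iodide and ketone are inert to K2CO3/MeI.

Step 4
Reactants: 4 1-[3-iodo-2-methoxy-4-(methoxymethoxy)phenyl]ethanone
Product: 5 1-[2-methoxy-4-(methoxymethoxy)-3-(3-methylbut-2-enyl)phenyl]ethanone
Conditions: prenylSnBu3 (1.3 equiv), Pd2(dba)3 (2.5 mol %), AsPh3 (10 mol %), DMF, 80 °C
Reagents that add atoms: tributyl(3-methylbut-2-enyl)stannane, CCCC[Sn](CCCC)(CCCC)CC=C(C)C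
Why: In this Stille coupling the prenyl-Pd species equilibrates through the π-allyl form and reductively eliminates at the unhindered primary terminus, which gives the linear prenyl arene at the position fixed by the iodide.

Step 5
Reactants: 6 4-hydroxy-3-iodobenzaldehyde
Product: 7 3-iodo-4-(methoxymethoxy)benzaldehyde
Conditions: MOMCl (1.2 equiv), K2CO3 (1.5 equiv), acetone, 0 °C to rt
Reagents that add atoms: chloromethyl methyl ether, COCCl
Why: This is a simple Williamson-type O-alkylation of an acidic para-formyl phenol.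

Step 6
Reactants: 7 3-iodo-4-(methoxymethoxy)benzaldehyde
Product: 8 4-(methoxymethoxy)-3-(3-methylbut-2-enyl)benzaldehyde
Conditions: prenylSnBu3 (1.2 equiv), Pd2(dba)3 (2.5 mol %), AsPh3 (10 mol %), DMF, 80 °C
Reagents that add atoms: tributyl(3-methylbut-2-enyl)stannane, CCCC[Sn](CCCC)(CCCC)CC=C(C)C
Why: This Stille coupling uses an activated, mono-ortho-substituted aryl iodide, gives the linear prenyl product as in step 4, and leaves the aldehyde and MOM ether untouched.

Step 7
Reactants: 5 1-[2-methoxy-4-(methoxymethoxy)-3-(3-methylbut-2-enyl)phenyl]ethanone; 8 4-(methoxymethoxy)-3-(3-methylbut-2-enyl)benzaldehyde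
Product: 12 1-[2-methoxy-4-(methoxymethoxy)-3-(3-methylbut-2-enyl)phenyl]-3-[4-(methoxymethoxy)-3-(3-methylbut-2-enyl)phenyl]propane-1,3-dione, via bromomagnesium enolate 9 (not isolated), via acyl azolium bromide 10 (not isolated), via bromomagnesium diketonate 11 (not isolated)
Conditions: 5 (1.0 equiv), 2-mesityl-6,7-dihydro-5H-pyrrolo[2,1-c][1,2,4]triazol-2-ium BF4 (15 mol %), 3,3',5,5'-tetra-tert-butyl-4,4'-diphenoquinone (DQ, 1.3 equiv), MgBr2·OEt2 (3 equiv), iPr2NEt (5 equiv), 4 Å MS, CH2Cl2, 23 °C, 8 (1.2 equiv) added over 6 h; then 1 M HCl, 0 °C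
Reagents that add atoms: none
Why: Proposed new method: an oxidative NHC/Mg(II) dual-activation cross-dehydrogenative coupling of an aldehyde C–H with a methyl ketone α-C–H, in which the triazolylidene adds to 8, the Breslow intermediate is oxidised irreversibly by DQ to acyl azolium 10, MgBr2/iPr2NEt soft-enolises 5 (helped by 2-OMe/C=O chelation) to 9, and 9 attacks 10 at carbon through a Mg-bridged closed transition state that expels the carbene and gives 12, which is trapped as chelate 11 so that it neither protonates the carbene nor acylates again; the competing Mg aldol addition is reversible and is starved by slow addition of 8, any O-acyl enol ester is re-ionised by the carbene and funnelled to the thermodynamic C-acyl product, and the hindered hydroquinone from DQ is not acylated; the closest known reaction types are oxidative NHC-catalysed esterification of aldehydes via acyl azoliums, cooperative NHC/Mg(II) Lewis acid catalysis, and the MgBr2·OEt2/iPr2NEt soft-enolisation crossed-Claisen acylation of ketones with preformed activated acyl donors.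

Step 8
Reactants: 12 1-[2-methoxy-4-(methoxymethoxy)-3-(3-methylbut-2-enyl)phenyl]-3-[4-(methoxymethoxy)-3-(3-methylbut-2-enyl)phenyl]propane-1,3-dione
Product: 13 1-[4-hydroxy-2-methoxy-3-(3-methylbut-2-enyl)phenyl]-3-[4-hydroxy-3-(3-methylbut-2-enyl)phenyl]propane-1,3-dione
Conditions: conc. HCl (cat.), MeOH, 40 °C, 2–3 h
Reagents that add atoms: none
Why: Acid-catalysed acetal exchange moves both MOM groups to methanol under conditions too mild for chroman formation from the ortho-prenyl phenols, and the 2-OMe group rules out flavone closure.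

## Compound list
1 | 1-(2,4-dihydroxyphenyl)ethanone (2,4-dihydroxyacetophenone) | CC(=O)c1ccc(O)cc1O | starting material
2 | 1-(2,4-dihydroxy-3-iodophenyl)ethanone | CC(=O)c1ccc(O)c(I)c1O | intermediate
3 | 1-[2-hydroxy-3-iodo-4-(methoxymethoxy)phenyl]ethanone | CC(=O)c1ccc(OCOC)c(I)c1O | intermediate
4 | 1-[3-iodo-2-methoxy-4-(methoxymethoxy)phenyl]ethanone | CC(=O)c1ccc(OCOC)c(I)c1OC | intermediate
5 | 1-[2-methoxy-4-(methoxymethoxy)-3-(3-methylbut-2-enyl)phenyl]ethanone | CC(=O)c1ccc(OCOC)c(CC=C(C)C)c1OC | intermediate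
6 | 4-hydroxy-3-iodobenzaldehyde | O=Cc1ccc(O)c(I)c1 | starting material
7 | 3-iodo-4-(methoxymethoxy)benzaldehyde | O=Cc1ccc(OCOC)c(I)c1 | intermediate
8 | 4-(methoxymethoxy)-3-(3-methylbut-2-enyl)benzaldehyde | O=Cc1ccc(OCOC)c(CC=C(C)C)c1 | intermediate
9 | bromomagnesium enolate of 5 (not isolated) | C=C(O[Mg]Br)c1ccc(OCOC)c(CC=C(C)C)c1OC | intermediate
10 | 2-mesityl-3-[4-(methoxymethoxy)-3-(3-methylbut-2-enyl)benzoyl]-6,7-dihydro-5H-pyrrolo[2,1-c][1,2,4]triazol-2-ium bromide (not isolated) | Cc1cc(C)c(c(C)c1)-[n+]1nc2CCCn2c1C(=O)c1ccc(OCOC)c(CC=C(C)C)c1.[Br-] | intermediate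
11 | bromomagnesium (Z)-enolate chelate of 12 (not isolated) | COCOc1ccc(cc1CC=C(C)C)C(=O)/C=C(\O[Mg]Br)c1ccc(OCOC)c(CC=C(C)C)c1OC | intermediate
12 | 1-[2-methoxy-4-(methoxymethoxy)-3-(3-methylbut-2-enyl)phenyl]-3-[4-(methoxymethoxy)-3-(3-methylbut-2-enyl)phenyl]propane-1,3-dione | COCOc1ccc(cc1CC=C(C)C)C(=O)CC(=O)c1ccc(OCOC)c(CC=C(C)C)c1OC | intermediate
13 | 1-[4-hydroxy-2-methoxy-3-(3-methylbut-2-enyl)phenyl]-3-[4-hydroxy-3-(3-methylbut-2-enyl)phenyl]propane-1,3-dione (CNP0167758.0, achiral) | COc1c(C(=O)CC(=O)c2ccc(O)c(CC=C(C)C)c2)ccc(O)c1CC=C(C)C | target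

## Counts and risks
- Total step count: 8.
- Longest linear sequence: 6 (steps 1, 2, 3, 4, 7, 8).

**Step 7, the new reaction, is the most likely to fail.** Mg-promoted aldol or Claisen–Schmidt chemistry of 8, binding of the carbene to Mg(II), or unproductive O-acylation could win. The fallback uses only known chemistry, sets out from 5 and 8, and comes back at 12. The lithium enolate of 5 (LDA, THF, −78 °C) is added to 8 to give racemic 3-hydroxy-1-[2-methoxy-4-(methoxymethoxy)-3-(3-methylbut-2-enyl)phenyl]-3-[4-(methoxymethoxy)-3-(3-methylbut-2-enyl)phenyl]propan-1-one F1. IBX (EtOAc, 75 °C) then oxidises this β-hydroxy ketone to 12, which removes the transient stereocentre.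

**Step 4 comes second.** The iodide is flanked by two alkoxy groups, so slow transmetalation, protodeiodination or some reverse-prenyl product are possible. The fallback replaces cross-coupling with a sigmatropic route, sets out from 1, and comes back at 5.
- Allyl bromide/K2CO3 (acetone, reflux) alkylates the non-chelated 4-OH to give 1-[4-(allyloxy)-2-hydroxyphenyl]ethanone F2.
- Aromatic Claisen rearrangement (N,N-diethylaniline, 200 °C) goes to C3 and gives 1-(3-allyl-2,4-dihydroxyphenyl)ethanone F3.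
- MOMCl/K2CO3 gives 1-[3-allyl-2-hydroxy-4-(methoxymethoxy)phenyl]ethanone F4.
- MeI/K2CO3 (DMF, 50 °C) gives 1-[3-allyl-2-methoxy-4-(methoxymethoxy)phenyl]ethanone F5.
- Cross-metathesis with excess 2-methylbut-2-ene (Grubbs II, 5 mol %, CH2Cl2, 40 °C) turns the allyl group into the prenyl group of 5.

**Step 8 comes third.** Acid could cyclise the freed ortho-prenyl phenols to chromans or add methanol across the prenyl alkenes. The fallback changes the order of events so that acid never meets a prenyl phenol. It sets out from 4 and 7 and comes back at 13.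
- The lithium enolate of 4 (LDA, THF, −78 °C) adds to 7 to give racemic 3-hydroxy-3-[3-iodo-4-(methoxymethoxy)phenyl]-1-[3-iodo-2-methoxy-4-(methoxymethoxy)phenyl]propan-1-one F6.
- IBX (EtOAc, 75 °C) gives 1-[3-iodo-2-methoxy-4-(methoxymethoxy)phenyl]-3-[3-iodo-4-(methoxymethoxy)phenyl]propane-1,3-dione F7.
- HCl/MeOH (50 °C) removes both MOM groups to give 1-(4-hydroxy-3-iodo-2-methoxyphenyl)-3-(4-hydroxy-3-iodophenyl)propane-1,3-dione F8.
- A double Stille coupling with prenylSnBu3 (2.6 equiv, Pd2(dba)3/AsPh3, DMF, 80 °C) installs both prenyl groups last and gives 13.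

## Further compounds
F1 | step 7 | racemic 3-hydroxy-1-[2-methoxy-4-(methoxymethoxy)-3-(3-methylbut-2-enyl)phenyl]-3-[4-(methoxymethoxy)-3-(3-methylbut-2-enyl)phenyl]propan-1-one | COCOc1ccc(cc1CC=C(C)C)C(O)CC(=O)c1ccc(OCOC)c(CC=C(C)C)c1OC
F2 | step 4 | 1-[4-(allyloxy)-2-hydroxyphenyl]ethanone | CC(=O)c1ccc(OCC=C)cc1O
F3 | step 4 | 1-(3-allyl-2,4-dihydroxyphenyl)ethanone | CC(=O)c1ccc(O)c(CC=C)c1O
F4 | step 4 | 1-[3-allyl-2-hydroxy-4-(methoxymethoxy)phenyl]ethanone | CC(=O)c1ccc(OCOC)c(CC=C)c1O
F5 | step 4 | 1-[3-allyl-2-methoxy-4-(methoxymethoxy)phenyl]ethanone | CC(=O)c1ccc(OCOC)c(CC=C)c1OC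
F6 | step 8 | racemic 3-hydroxy-3-[3-iodo-4-(methoxymethoxy)phenyl]-1-[3-iodo-2-methoxy-4-(methoxymethoxy)phenyl]propan-1-one | COCOc1ccc(cc1I)C(O)CC(=O)c1ccc(OCOC)c(I)c1OC
F7 | step 8 | 1-[3-iodo-2-methoxy-4-(methoxymethoxy)phenyl]-3-[3-iodo-4-(methoxymethoxy)phenyl]propane-1,3-dione | COCOc1ccc(cc1I)C(=O)CC(=O)c1ccc(OCOC)c(I)c1OC
F8 | step 8 | 1-(4-hydroxy-3-iodo-2-methoxyphenyl)-3-(4-hydroxy-3-iodophenyl)propane-1,3-dione | Oc1ccc(cc1I)C(=O)CC(=O)c1ccc(O)c(I)c1OC
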